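(The readings were generated by integration with constants of no real substance; scatter was added.)

| flask | substrate | free enzyme | temperature | remark | time |
|---|---|---|---|---|---|
| gamma | 0.050 M (in portions, 3) | 12 µM | 14 °C | run made earlier; portions every 1.0 h |  |
| beta | 0.050 M (in portions, 3) | 50 µM | 22 °C | run made earlier; portions every 1.0 h |  |
| alpha | 0.025 M (in portions, 3) | 25 µM | 14 °C | run made earlier; portions every 1.0 h |  |
| green | 0.050 M | 25 µM | 10 °C | everything together at the start | 20 h |
| violet | 0.050 M (in portions, 3) | 25 µM | 25 °C | the portions of substrate follow each other after 1.0 h, the first at the start | 20 h |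

- gamma (time / h: product / %): 5.00: 84.5; 10.0: 93.7; 15.0: 95.8; 20.0: 97.4
- beta (time / h: product / %): 1.50: 54.4; 4.00: 95.9; 8.00: 97.7; 12.0: 98.7
- alpha (time / h: product / %): 5.00: 86.6; 10.0: 94.4; 15.0: 95.8; 20.0: 97.5

(standard deviation of a reading: 0.5 percentage points)

1. the winner by amount of product, in percent of the substrate charged; "neither" if no more than 2 percentage points parts them (green / violet / neither)
2. how much product is there at the end, in percent of the substrate charged: green
3. how much product is there at the end, in percent of the substrate charged: violet

- the analysis behind the earlier runs scatters by 0.5 percentage points, standard deviation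

**Two charges.** In this stirred vessel of constant volume, free enzyme turns substrate into product. Follow one substrate molecule: its chance per hour of being turned seems to grow with c(free enzyme) and with c(substrate) around it. Gamma and alpha differ in both charges, yet the products of the two charges stand at a ratio of 0.960, and the runs read 84.5 % and 86.6 % at 5.00 h. We therefore take the rate as c(free enzyme) times c(substrate) squared, second order in substrate. The reciprocal of the unreacted fraction then climbs in a straight line.

**Clock rate.** We scale that slope to the charge of green and violet. Between 5.00 h and 15.0 h, gamma gives 3.62 h⁻¹ and alpha gives 3.27 h⁻¹. These come from different charges, and each is a clock rate, the hourly climb of the reciprocal at 14 °C.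

**Beta's slopes.** Beta's last portion went in at 2.00 h. That portion is a third of the charge, so the reciprocal then stood at 3 at most. Up to 4.00 h this gives 10.7 h⁻¹, but from 4.00 h to 12.0 h it gives a lower 6.57 h⁻¹. The same scatter of 0.5 percentage points sits on a residue of 1.30 % late and 4.10 % early, and the reciprocal magnifies it, so we keep the early slope. Scaled, it is 5.35 h⁻¹ at 22 °C, a factor of 1.48 over gamma's clock rate and of 1.64 over alpha's.

**Our reckoning.** Stretching each factor over the degrees, gamma leads to 2.97 h⁻¹ for green and alpha to 2.56 h⁻¹. Their mean, 2.77 h⁻¹, is green's clock rate, the hourly climb of the reciprocal at 10 °C, and it gives 98.2 %. From beta, the same two factors lead to 6.19 h⁻¹ and 6.43 h⁻¹ for violet. Their mean, 6.31 h⁻¹, counted from violet's last portion, gives 99.1 %. They part by 0.90 points, inside the margin.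

**The forecast.** It says neither: green 98.3 % (97.7 % to 98.8 %) and violet 98.5 % (97.2 % to 99.3 %). It holds violet lower than we do, noting that “beta's tail lags, suggesting enzyme decay when warm”.

**The result.** Green ends at 98.3 % and violet at 99.1 %, so the answer is neither.

    free enzyme → unfolded enzyme (k = 0.00230 h⁻¹, Ea = 209 kJ mol⁻¹)
    substrate + free enzyme → product + free enzyme, rate k2*[substrate]^2*[free enzyme]/(1 + ([substrate]/Kh2)^2) (48.0 mM, k = 5.20 × 10⁶ M⁻² h⁻¹, Ea = 36.0 kJ mol⁻¹)
    (constants at 25 °C)

**Enzyme's time.** In violet, the half-life of free enzyme by its loss to unfolded enzyme is 13 d, far longer than the 20 h of the run. At 20.0 h violet's free enzyme stands at 95.5 % and its unfolded enzyme at 4.50 %. Green's clock rate of 2.77 h⁻¹, carried to 200 h, gives a residue of 0.180 %, and green then holds substrate at 0.166 %.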